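| flask | G | D | remark | time |
|---|---|---|---|---|
| noon | 0.037 M | 200 mM (held) | run made earlier |  |
| autumn | 0.30 M | 200 mM (held) | run made earlier |  |
| birch | 0.060 M | 200 mM (held) |  | 20 min |
| alder | 0.12 M | 200 mM (held) |  | 20 min |
| elm | 0.25 M | 200 mM (held) |  | 20 min |
| cedar | 0.50 M | 200 mM (held) |  | 20 min |

| run | time / min | L / % | G / % |
|---|---|---|---|
| noon | 0.833 | 0.7 | 90.8 |
| noon | 2.00 | 0.5 | 78.8 |
| noon | 4.00 | 1.3 | 62.5 |
| noon | 6.00 | 2.5 | 52.2 |
| noon | 8.00 | 4.4 | 44.4 |
| noon | 12.0 | 8.8 | 34.0 |
| noon | 15.0 | 11.1 | 28.7 |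
| autumn | 1.00 | 0.1 | 89.8 |
| autumn | 1.50 | 0.1 | 84.4 |
| autumn | 2.50 | 1.2 | 74.6 |
| autumn | 4.00 | 2.2 | 63.1 |
| autumn | 6.00 | 3.3 | 52.0 |
| autumn | 10.0 | 7.1 | 39.0 |
| autumn | 15.0 | 11.3 | 30.4 |

(scatter of a reading: 0.5 percentage points)

- at the start none of D is in solution
- "hardly changes" means that all values lie within two and a half points (for a concentration: within two and a half percent of the largest)

1. [L] at the end for birch, alder, elm, cedar, in this order
2. how that number moves from the first to the last of them (rises all the way / falls, then rises / rises, then falls / falls all the way / hardly changes)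

Lay a ruler from the origin through the last L reading and you have assumed that L was made at full rate from the first minute, which nobody has shown. So take two versions of the flask that you can integrate in your head. If the rate of L is constant, L grows as time; if the rate grows in proportion to time, L grows as the square of time. Scaled from noon's 11.1 % at 15.0 min, the first version puts L at 5.92 % at 8.00 min and the second at 3.16 %. The reading there is 4.4 %, so noon lies between them, and as my estimate I let L go as time to a power n. Read from the readings, with their scatter, n is 1.47 in noon and 1.34 in autumn; I take 1.41.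

Noon and autumn, with 0.037 M and 0.30 M of G, differ at 15.0 min by 0.2 percentage points, inside the scatter, which is pseudo-first-order behaviour at held D. Their mean there is 11.2 %. At 20 min the two versions give 14.9 % and 19.9 %, and n gives 16.8 %. Call this the L share f, the part of the G charged that stands as L at that time. Multiplied by the charges, f gives my row: 0.0101 M, 0.0201 M, 0.0420 M and 0.0840 M, rising with the charge, though cedar's charge lies above both earlier runs.

The forecast is lower than my row, with 0.0093 M, 0.0186 M, 0.0388 M and 0.0775 M, “rising in proportion to the charge”, and its shape is: rises all the way.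

The flask gives 0.0105 M, 0.0209 M, 0.0434 M and 0.0864 M: rises all the way.

    G + Z ⇌ E (K = 11.0 M⁻¹, k = 0.00875 M⁻¹ s⁻¹)
    E ⇌ L + Q (K = 24.0 M, k = 4.05 × 10⁻⁴ s⁻¹)
    G ⇌ J (K = 0.470, k = 4.79 × 10⁻⁴ s⁻¹)
    D ⇌ Z, rate k4*(csat - [Z]) (kL = 0.110 s⁻¹)

Against f of 16.8 %, birch holds 17.4 % as L at 20.0 min; for cedar at 10.0 min the same rule gives 6.33 %, and cedar holds 6.70 %. In birch, G went early into E and J, leaving G at 38.4 % with E at 42.3 % and J at 12.5 % by 10.0 min; after that E stood nearly level, at 43.2 % by 20.0 min, while it passed on to L + Q. In cedar, the largest charge, Z stood at 0.198 M at 10.0 min and 0.199 M at 20.0 min.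

The runs come from a simulation for substances that don't exist, noise included.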